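Slowness is my first worry here: in winter, the coldest flask, the substrate may barely reach target in the time given, while the warm flasks open the losses.

the same everywhere: substrate 0.050 M; time 2.5 min

| run | temperature | remark |
|---|---|---|
| winter | −25 °C |  |
| dusk | 0 °C |  |
| spring |  | at −25 °C until 50 s, from then on at 25 °C |
| dawn | 25 °C |  |

1. the flask that comes out highest in amount of target, in percent of the substrate charged, or "all alike" when all lie within 1.5 percentage points (winter / dusk / spring / dawn / all alike)
2. target at the end, in percent of the substrate charged, winter
3. target at the end, in percent of the substrate charged, dusk
4. target at the end, in percent of the substrate charged, spring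
5. target at the end, in percent of the substrate charged, dawn

- percent here means substrate units held: one self-condensation product or side product counts as two
- for a step with 2 of a species take k times the square, and two of it per event
- all constants are for 25 °C and move with temperature by the activation energies and enthalpies
- in a conversion other conformer counts as not yet reacted

    2 other conformer → self-condensation product (k1 = 16 M⁻¹ s⁻¹, Ea1 = 44.0 kJ mol⁻¹)
    substrate ⇌ other conformer (K2 = 0.63, k2 = 0.092 s⁻¹, Ea2 = 69.0 kJ mol⁻¹, ΔH2 = 20.0 kJ mol⁻¹)
    other conformer → isomer of the product (k3 = 0.027 s⁻¹, Ea3 = 81.0 kJ mol⁻¹)
    substrate ⇌ target (K4 = 2.0, k4 = 0.069 s⁻¹, Ea4 = 71.0 kJ mol⁻¹, ΔH4 = −14.0 kJ mol⁻¹)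
    substrate + target → side product (k5 = 0.53 M⁻¹ s⁻¹, Ea5 = 37.0 kJ mol⁻¹)
    (constants at 25 °C)

I begin with substrate ⇌ target and nothing else, and I count in fractions of the charge. Target then climbs towards the share K over one plus K, where K is the equilibrium constant of that step. The climb runs at the forward constant plus the back constant. In winter K is 6.24 and the forward constant is 0.0129 min⁻¹, so target stands at 3.17% after 2.5 min. I call this the reach: the fraction of the charge that target attains in a flask's time with every other step left out.

In dusk, at 0 °C, K is 3.35 and the forward constant is 0.301 min⁻¹, so the reach is 48.0%. In dawn it is 66.7%. The cold start of spring yields hardly any target, so I start the spring clock at the change and get 66.7%.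

Now I add substrate ⇌ other conformer, with equilibrium constant K′. In balance it parks material away from target, and the share not parked is one plus K over one plus K plus K′. K′ is 0.124 in winter, 0.301 in dusk and 0.63 at 25 °C. The shares are 98.3% in winter, 93.5% in dusk, and 82.6% in spring and dawn.

Then comes the loss by pairing. I take substrate and other conformer as balanced, so other conformer holds the share K′ over one plus K′ of what stands outside target. Pairing goes with the square of other conformer, so I use a second-order form. The pairing constant is twice the constant of that step, times the charge, times the square of that share. It is 0.0327 min⁻¹ in winter, 1.01 min⁻¹ in dusk and 14.3 min⁻¹ at 25 °C. The kept fraction is one over one plus the pairing constant, times the time, times the square of the part of the charge outside the reach. I hold that part at its end value and leave out the isomer of the product and the side product, so this is a rough reckoning. The kept fractions are 92.9% for winter, 59.4% for dusk, 27.4% for spring and 20.1% for dawn.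

Reach times unparked share times kept fraction gives me 2.89% for winter, 26.7% for dusk, 15.1% for spring and 11.1% for dawn. My highest flask is dusk.

The forecast names dusk, with 2.8%, 28%, 10% and 6.7% in the order winter, dusk, spring, dawn, on the ground that “At 0 °C the equilibrium favours target more, the conformer is less populated and the loss steps are slower”.

The simulation puts dusk highest, with winter 2.82%, dusk 26.9%, spring 13.8% and dawn 8.97%. Winter ends below its reach of 3.17%. In winter the relaxation half-life of substrate and target, 46.3 min, is long against the 2.5 min of the flask, and it is longer than the 3.78 min of substrate and other conformer.

A flask like winter kept at 0 °C has a reach of 48.0%, and the unparked share and kept fraction bring that to 26.7%. The simulation gives that neighbour 26.9%.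

All constants belong to no real substance; the result is computed.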